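**Plan**
- Ring B carries the C6 ketone next to the C7 tertiary methyl carbinol, which is an α-ketol. After removing the protecting groups, the retrosynthesis cuts C7–C8 and rejoins C6–C8, contracting ring B to a pyran-fused 1-acetyl-2-chlorocyclopent-2-enol.
- Further cuts are C6–C7 (acyl-anion addition to a C6 ketone), C5–Cl, O2–C3 (ring A), C4a–C4 (acetylide addition plus 1,3-carbonyl transposition) and C8a–C1 (formaldehyde aldol).
- Forward, the five-membered carbocycle is bought as 2-acetylcyclopentanone and the dienyne side chain is joined at C4a. Ring A then closes by 6-endo-dig hydroalkoxylation, and ring B arises last by the five-to-six ring expansion.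
- The side-chain centre comes from (S)-2-methylbutan-1-ol. C8 and C8a are set together by CBS desymmetrisation of an achiral enedione.
- C6 follows from addition anti to the C8 silyl ether and the dioxolane. C7 follows from C6 through an aluminium chelate.

Key step: step 19

Remark 1: atom labels C1–C9 are those of the target (isochromene numbering, C9 = acetyl carbonyl on C8a) and are kept for all intermediates. In the names of the cyclopenta[c]pyrans, positions 7 and 7a are labels C8 and C8a. TBS = tert-butyldimethylsilyl. Compounds 9–12 are racemates whose only stereocentre disappears in achiral 13.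
Remark 2 (assumption): in the CBS model for step 11, the quaternary carbon is taken as the large flank and the vinylic carbon as the small flank of the carbonyl. This assigns the (R)-catalyst.

**Step 1**
Reactants: 1 (S)-2-methylbutan-1-ol
Product: 3 ethyl (2E,4S)-2,4-dimethylhex-2-enoate, via (S)-2-methylbutanal 2 (not isolated)
Conditions: TEMPO (10 mol %), PhI(OAc)2, CH2Cl2, rt; then Ph3P=C(CH3)CO2Et, rt
Reagents that add atoms: ethyl 2-(triphenyl-λ5-phosphanylidene)propanoate, CCOC(=O)C(C)=P(c1ccccc1)(c1ccccc1)c1ccccc1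
Why: The oxoammonium (TEMPO/PhI(OAc)2) oxidation stops at the aldehyde under near-neutral conditions that should spare the α-stereocentre, and Wittig olefination with the stabilised α-branched ylide in the same flask should give the E-trisubstituted enoate without handling the volatile, epimerisable aldehyde.

**Step 2**
Reactants: 3 ethyl (2E,4S)-2,4-dimethylhex-2-enoate
Product: 4 (2E,4S)-2,4-dimethylhex-2-en-1-ol
Conditions: i-Bu2AlH (2.2 equiv), CH2Cl2, −78 °C
Reagents that add atoms: none
Why: Low-temperature i-Bu2AlH reduction is the standard 1,2-reduction of an unsaturated ester to the allylic alcohol and touches neither the alkene geometry nor the stereocentre.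

**Step 3**
Reactants: 4 (2E,4S)-2,4-dimethylhex-2-en-1-ol
Product: 5 (2E,4S)-2,4-dimethylhex-2-enal
Conditions: MnO2 (excess), CH2Cl2, rt
Reagents that add atoms: none
Why: MnO2 is a chemoselective allylic alcohol oxidation that should give the enal without over-oxidation or loss of alkene geometry.

**Step 4**
Reactants: 5 (2E,4S)-2,4-dimethylhex-2-enal
Product: 6 [(3E,5E,7S)-5,7-dimethylnona-3,5-dien-1-yn-1-yl]trimethylsilane
Conditions: (EtO)2P(O)CH2C≡CSiMe3, LiN(SiMe3)2, THF, −78 to 0 °C
Reagents that add atoms: diethyl [3-(trimethylsilyl)prop-2-yn-1-yl]phosphonate, CCOP(=O)(CC#C[Si](C)(C)C)OCC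
Why: Horner–Wadsworth–Emmons olefination with the lithiated propargylic phosphonate is a known E-selective entry to conjugated enynes, and the silyl cap keeps the alkyne terminus from being deprotonated.

**Step 5**
Reactants: 6 [(3E,5E,7S)-5,7-dimethylnona-3,5-dien-1-yn-1-yl]trimethylsilane
Product: 7 (3E,5E,7S)-5,7-dimethylnona-3,5-dien-1-yne
Conditions: K2CO3 (cat.), MeOH, rt
Reagents that add atoms: none
Why: Carbonate-catalysed methanolysis of the C(sp)–Si bond is the routine protiodesilylation of alkynylsilanes and leaves the diene untouched.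

**Step 6**
Reactants: 8 2-acetylcyclopentan-1-one
Product: 9 rac-2-acetyl-2-(hydroxymethyl)cyclopentan-1-one
Conditions: 37 % aq HCHO (1.5 equiv), KHCO3 (cat.), THF/H2O, 0 °C to rt
Reagents that add atoms: formaldehyde, C=O
Why: In this Tollens-type crossed aldol (hydroxymethylation of a 1,3-dicarbonyl) the only acidic C–H lies between the two carbonyls, so C1 is attached at C8a and the quaternary carbon forms as a racemate that is of no consequence because it converges on achiral 13.

**Step 7**
Reactants: 9 rac-2-acetyl-2-(hydroxymethyl)cyclopentan-1-one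
Product: 10 rac-2-acetyl-2-[(TBSO)methyl]cyclopentan-1-one
Conditions: TBSCl, imidazole, DMF, 0 °C to rt
Reagents that add atoms: tert-butyldimethylsilyl chloride, CC(C)(C)[Si](C)(C)Cl
Why: Imidazole-promoted silylation of the primary alcohol is routine, blocks retro-aldol loss of formaldehyde and masks the future O2 until ring A is closed.

**Step 8**
Reactants: 10 rac-2-acetyl-2-[(TBSO)methyl]cyclopentan-1-one
Product: 11 rac-5-acetyl-5-[(TBSO)methyl]cyclopent-2-en-1-one
Conditions: 2-iodoxybenzoic acid (IBX, 2.5 equiv), DMSO, 70 °C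
Reagents that add atoms: none
Why: IBX-mediated α,β-dehydrogenation of ketones can act only on the ring C5–C6 unit, because the acetyl group has no β-hydrogen and C8a is quaternary, and the new conjugation differentiates the two ketones for step 9.

**Step 9**
Reactants: 11 rac-5-acetyl-5-[(TBSO)methyl]cyclopent-2-en-1-one
Product: 12 rac-5-[(TBSO)methyl]-5-(2-methyl-1,3-dioxolan-2-yl)cyclopent-2-en-1-one
Conditions: Me3SiOCH2CH2OSiMe3, Me3SiOTf (10 mol %), CH2Cl2, −78 to −20 °C
Reagents that add atoms: 1,2-bis(trimethylsilyloxy)ethane, C[Si](C)(C)OCCO[Si](C)(C)C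
Why: Ketalisation under Noyori conditions is known to take saturated ketones in preference to conjugated enones, so only the C9 acetyl carbonyl should become the dioxolane.

**Step 10**
Reactants: 12 rac-5-[(TBSO)methyl]-5-(2-methyl-1,3-dioxolan-2-yl)cyclopent-2-en-1-one
Product: 13 2-[(TBSO)methyl]-2-(2-methyl-1,3-dioxolan-2-yl)cyclopent-4-ene-1,3-dione (achiral)
Conditions: Pd(OH)2/C (5 mol %), t-BuOOH (5 equiv), K2CO3 (0.25 equiv), CH2Cl2, 4 °C to rt
Reagents that add atoms: tert-butyl hydroperoxide, CC(C)(C)OO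
Why: Palladium-catalysed hydroperoxide oxidation of an enone at its γ-methylene (allylic peroxidation, then Kornblum–DeLaMare fragmentation) is a known route to 1,4-enediones, and C8 is the only allylic C–H position.

**Step 11**
Reactants: 13 2-[(TBSO)methyl]-2-(2-methyl-1,3-dioxolan-2-yl)cyclopent-4-ene-1,3-dione
Product: 14 (4S,5S)-4-hydroxy-5-[(TBSO)methyl]-5-(2-methyl-1,3-dioxolan-2-yl)cyclopent-2-en-1-one
Conditions: (3aR)-1-methyl-3,3-diphenyltetrahydro-1H,3H-pyrrolo[1,2-c][1,3,2]oxazaborole ((R)-Me-CBS, 20 mol %), catecholborane (1.2 equiv), toluene, −78 °C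
Reagents that add atoms: none
Why: In this Corey–Bakshi–Shibata reduction used as a desymmetrisation, the (R)-catalyst should deliver hydride to one enantiotopic carbonyl from the face anti to the bulky dioxolane (matched case, the other carbonyl being mismatched), which sets C8 with its OH cis to the masked acetyl and sets C8a at the same time.

**Step 12**
Reactants: 14 (4S,5S)-4-hydroxy-5-[(TBSO)methyl]-5-(2-methyl-1,3-dioxolan-2-yl)cyclopent-2-en-1-one
Product: 15 (4S,5S)-4-(TBSO)-5-[(TBSO)methyl]-5-(2-methyl-1,3-dioxolan-2-yl)cyclopent-2-en-1-one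
Conditions: TBSOTf, 2,6-lutidine, CH2Cl2, −78 to 0 °C
Reagents that add atoms: tert-butyldimethylsilyl triflate, CC(C)(C)[Si](C)(C)OS(=O)(=O)C(F)(F)F
Why: The silyl triflate with a hindered pyridine base is the standard way to silylate a crowded secondary alcohol and avoids the basic conditions that could open the β-hydroxy ketone by retro-aldol.

**Step 13**
Reactants: 7 (3E,5E,7S)-5,7-dimethylnona-3,5-dien-1-yne; 15 (4S,5S)-4-(TBSO)-5-[(TBSO)methyl]-5-(2-methyl-1,3-dioxolan-2-yl)cyclopent-2-en-1-one
Product: 17 (1S,4S,5S)-4-(TBSO)-5-[(TBSO)methyl]-1-[(3E,5E,7S)-5,7-dimethylnona-3,5-dien-1-yn-1-yl]-5-(2-methyl-1,3-dioxolan-2-yl)cyclopent-2-en-1-ol, via lithium acetylide 16 (not isolated)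
Conditions: 7, n-BuLi, THF, −78 °C; then 15, −78 to −40 °C; H2O
Reagents that add atoms: none
Why: 1,2-Addition of a lithium acetylide to a cyclopentenone forms C4a–C4 reliably because the slim, hard nucleophile tolerates the neighbouring quaternary carbon and does not add in conjugate fashion, and the new carbinol centre (drawn for attack anti to the dioxolane) is erased in step 14.

**Step 14**
Reactants: 17 the tertiary alcohol of step 13
Product: 18 (4S,5R)-5-(TBSO)-4-[(TBSO)methyl]-3-[(3E,5E,7S)-5,7-dimethylnona-3,5-dien-1-yn-1-yl]-4-(2-methyl-1,3-dioxolan-2-yl)cyclopent-2-en-1-one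
Conditions: [C5H5NH][CrO3Cl] (pyridinium chlorochromate, 3 equiv), molecular sieves, CH2Cl2, rt
Reagents that add atoms: pyridinium chlorochromate (its oxo oxygen ends up on C6 through the [3,3] shift), [O-][Cr](=O)(=O)Cl.c1cc[nH+]cc1
Why: In the Babler–Dauben oxidative transposition the chromate ester of the tertiary allylic alcohol shifts [3,3] to C6 and is oxidised there, which moves the carbonyl to C6 and leaves C4a=C5 conjugated with the alkyne, as known for 1-alkynylcycloalk-2-enols.

**Step 15**
Reactants: 18 the bis-silylated enynone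
Product: 19 (4S,5R)-5-(TBSO)-3-[(3E,5E,7S)-5,7-dimethylnona-3,5-dien-1-yn-1-yl]-4-(hydroxymethyl)-4-(2-methyl-1,3-dioxolan-2-yl)cyclopent-2-en-1-one
Conditions: HF·pyridine, pyridine, THF, 0 °C
Reagents that add atoms: none
Why: Buffered HF·pyridine discriminates between a primary and a hindered secondary TBS ether, a routine selective desilylation that spares the dioxolane.

**Step 16**
Reactants: 19 the hydroxy enynone
Product: 20 (7R,7aS)-7-(TBSO)-3-[(1E,3E,5S)-3,5-dimethylhepta-1,3-dien-1-yl]-7a-(2-methyl-1,3-dioxolan-2-yl)-7,7a-dihydrocyclopenta[c]pyran-6(1H)-one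
Conditions: AuCl(PPh3) (5 mol %), AgOTf (5 mol %), CH2Cl2, rt
Reagents that add atoms: none
Why: Gold-catalysed intramolecular hydroalkoxylation closes ring A (O2–C3) in the 6-endo-dig mode, because C3 is the remote electrophilic terminus of the enynone and the alkyne carbon whose developing charge the dienyl group stabilises, whereas 5-exo attack at C4 would give a strained bicyclo[3.3.0] alkylidene ether.

**Step 17**
Reactants: 20 the bicyclic dienone
Product: 21 (7R,7aS)-5-chloro-7-(TBSO)-3-[(1E,3E,5S)-3,5-dimethylhepta-1,3-dien-1-yl]-7a-(2-methyl-1,3-dioxolan-2-yl)-7,7a-dihydrocyclopenta[c]pyran-6(1H)-one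
Conditions: N-chlorosuccinimide (1.05 equiv), MeCN, 0 °C, dark
Reagents that add atoms: N-chlorosuccinimide, O=C1CCC(=O)N1Cl
Why: Electrophilic chlorination should occur at C5, the nucleophilic terminus of the O2–C3=C4–C4a=C5 dienol ether and α-carbon of the vinylogous ester, in line with the C5 halogenation of azaphilone-type cores that carry the same side chain.

**Step 18**
Reactants: 21 the chloro dienone; 22 ethyl vinyl ether
Product: 25 (6S,7R,7aS)-6-acetyl-5-chloro-7-(TBSO)-3-[(1E,3E,5S)-3,5-dimethylhepta-1,3-dien-1-yl]-7a-(2-methyl-1,3-dioxolan-2-yl)-1,6,7,7a-tetrahydrocyclopenta[c]pyran-6-ol, via 1-ethoxyvinyllithium 23 (not isolated), via enol ether carbinol 24 (not isolated)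
Conditions: 22 (excess), t-BuLi, THF, −78 to 0 °C; then 21, −78 °C; then 0.5 M aq HCl, THF, 0 °C
Reagents that add atoms: water, O
Why: The acyl-anion equivalent 1-ethoxyvinyllithium adds 1,2 to the C6 ketone from the face opposite the C8 silyl ether and the C8a dioxolane, which sets C6 with its OH cis to the C8 oxygen, and brief dilute acid hydrolyses the very labile enol ether to the methyl ketone before the tertiary alcohol can ionise.

**Step 19**
Reactants: 25 the 1-acetyl-2-chlorocyclopentenol
Product: 27 (7R,8R,8aS)-5-chloro-8-(TBSO)-3-[(1E,3E,5S)-3,5-dimethylhepta-1,3-dien-1-yl]-7-hydroxy-7-methyl-8a-(2-methyl-1,3-dioxolan-2-yl)-1,7,8,8a-tetrahydro-6H-isochromen-6-one, via aluminium chelate 26 (not isolated)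
Conditions: Al(OtBu)3 (2 equiv), toluene, 60–80 °C; then H2O
Reagents that add atoms: none
Why: Alkoxide exchange binds the C6 oxygen to aluminium, which also coordinates the acetyl oxygen, so both C–O bonds are held syn-periplanar in a five-membered chelate and the C6–C8 σ bond lies over one face of the C7 carbonyl; C8 then shifts suprafacially from C6 to C7 with retention at C8 while C6 becomes the ketone. This is the α-ketol (acyloin) rearrangement of a 1-acylcycloalkanol, the reaction type behind the D-homoannulation of 17-hydroxy-20-oxo steroids. Ring B is formed not by an end-to-end cyclisation but by a one-carbon ring expansion, five to six, in which the exocyclic carbon C7 is inserted between C6 and C8. The only new stereocentre, C7, is fixed by the C6 configuration together with the syn chelate: with the acetyl group on the face opposite the C8 silyl ether, bonding of C8 to the exposed carbonyl face leaves CH3 on that face and OH cis to the C8 oxygen (7R), whereas an unchelated anti rotamer would give the epimer, hence aluminium rather than base. The selectivity needed is migration of C8 rather than vinylic C5, and it rests on the reversibility of the shift (only C8 migration gives a ketone conjugated through C4a=C5 and C3=C4 to O2), on the better migratory aptitude of an oxygen-bearing sp3 carbon than of a chlorine-bearing sp2 carbon, and on relief of cyclopentene strain. The electron-withdrawing acetyl and chlorine substituents should hold back ionisation of the tertiary allylic C6–O bond under this mild Lewis acid.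

**Step 20**
Reactants: 27 the ring-expanded silyl ether
Product: 28 (7R,8R,8aS)-5-chloro-3-[(1E,3E,5S)-3,5-dimethylhepta-1,3-dien-1-yl]-7,8-dihydroxy-7-methyl-8a-(2-methyl-1,3-dioxolan-2-yl)-1,7,8,8a-tetrahydro-6H-isochromen-6-one
Conditions: HF·pyridine, THF, 0 °C to rt
Reagents that add atoms: none
Why: Cleaving the remaining silyl ether with an acidic fluoride source rather than a basic one avoids retro-aldol opening of the β-hydroxy ketone array.

**Step 21**
Reactants: 28 the diol ketal
Product: 29 (7R,8R,8aS)-8a-acetyl-5-chloro-3-[(1E,3E,5S)-3,5-dimethylhepta-1,3-dien-1-yl]-7,8-dihydroxy-7-methyl-1,7,8,8a-tetrahydro-6H-isochromen-6-one (CNP0307047.1)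
Conditions: 1 M aq HCl, THF, rt
Reagents that add atoms: water, O
Why: Acid-catalysed ketal hydrolysis unmasks the C9 ketone, and the stereocentres should survive because C8a is quaternary (no β-elimination) and the conjugated α-ketol is already the thermodynamic isomer.

**Compound list**
1 | (S)-2-methylbutan-1-ol | CC[C@H](C)CO | starting material
2 | (S)-2-methylbutanal | CC[C@H](C)C=O | intermediate
3 | ethyl (2E,4S)-2,4-dimethylhex-2-enoate | CC[C@H](C)/C=C(C)/C(=O)OCC | intermediate
4 | (2E,4S)-2,4-dimethylhex-2-en-1-ol | CC[C@H](C)/C=C(C)/CO | intermediate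
5 | (2E,4S)-2,4-dimethylhex-2-enal | CC[C@H](C)/C=C(C)/C=O | intermediate
6 | [(3E,5E,7S)-5,7-dimethylnona-3,5-dien-1-yn-1-yl]trimethylsilane | CC[C@H](C)/C=C(C)/C=C/C#C[Si](C)(C)C | intermediate
7 | (3E,5E,7S)-5,7-dimethylnona-3,5-dien-1-yne | CC[C@H](C)/C=C(C)/C=C/C#C | intermediate
8 | 2-acetylcyclopentan-1-one | CC(=O)C1CCCC1=O | starting material
9 | rac-2-acetyl-2-(hydroxymethyl)cyclopentan-1-one | CC(=O)C1(CO)CCCC1=O | intermediate
10 | rac-2-acetyl-2-[(TBSO)methyl]cyclopentan-1-one | CC(=O)C1(CO[Si](C)(C)C(C)(C)C)CCCC1=O | intermediate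
11 | rac-5-acetyl-5-[(TBSO)methyl]cyclopent-2-en-1-one | CC(=O)C1(CO[Si](C)(C)C(C)(C)C)CC=CC1=O | intermediate
12 | rac-5-[(TBSO)methyl]-5-(2-methyl-1,3-dioxolan-2-yl)cyclopent-2-en-1-one | CC1(OCCO1)C2(CO[Si](C)(C)C(C)(C)C)CC=CC2=O | intermediate
13 | 2-[(TBSO)methyl]-2-(2-methyl-1,3-dioxolan-2-yl)cyclopent-4-ene-1,3-dione (achiral) | CC1(OCCO1)C2(CO[Si](C)(C)C(C)(C)C)C(=O)C=CC2=O | intermediate
14 | (4S,5S)-4-hydroxy-5-[(TBSO)methyl]-5-(2-methyl-1,3-dioxolan-2-yl)cyclopent-2-en-1-one | O=C1C=C[C@H](O)[C@@]1(C2(C)OCCO2)CO[Si](C)(C)C(C)(C)C | intermediate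
15 | (4S,5S)-4-(TBSO)-5-[(TBSO)methyl]-5-(2-methyl-1,3-dioxolan-2-yl)cyclopent-2-en-1-one | O=C1C=C[C@H](O[Si](C)(C)C(C)(C)C)[C@@]1(C2(C)OCCO2)CO[Si](C)(C)C(C)(C)C | intermediate
16 | lithium (3E,5E,7S)-5,7-dimethylnona-3,5-dien-1-yn-1-ide | CC[C@H](C)/C=C(C)/C=C/C#C[Li] | intermediate
17 | (1S,4S,5S)-1-alkynyl-4-(TBSO)-5-[(TBSO)methyl]-5-(2-methyl-1,3-dioxolan-2-yl)cyclopent-2-en-1-ol | CC[C@H](C)/C=C(C)/C=C/C#C[C@@]1(O)C=C[C@H](O[Si](C)(C)C(C)(C)C)[C@@]1(C2(C)OCCO2)CO[Si](C)(C)C(C)(C)C | intermediate
18 | (4S,5R)-3-alkynyl-5-(TBSO)-4-[(TBSO)methyl]-4-(2-methyl-1,3-dioxolan-2-yl)cyclopent-2-en-1-one | CC[C@H](C)/C=C(C)/C=C/C#CC1=CC(=O)[C@H](O[Si](C)(C)C(C)(C)C)[C@@]1(C2(C)OCCO2)CO[Si](C)(C)C(C)(C)C | intermediate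
19 | (4S,5R)-3-alkynyl-5-(TBSO)-4-(hydroxymethyl)-4-(2-methyl-1,3-dioxolan-2-yl)cyclopent-2-en-1-one | CC[C@H](C)/C=C(C)/C=C/C#CC1=CC(=O)[C@H](O[Si](C)(C)C(C)(C)C)[C@@]1(C2(C)OCCO2)CO | intermediate
20 | (7R,7aS)-7-(TBSO)-3-dienyl-7a-(2-methyl-1,3-dioxolan-2-yl)-7,7a-dihydrocyclopenta[c]pyran-6(1H)-one | CC[C@H](C)/C=C(C)/C=C/C1=CC2=CC(=O)[C@H](O[Si](C)(C)C(C)(C)C)[C@@]2(C3(C)OCCO3)CO1 | intermediate
21 | (7R,7aS)-5-chloro derivative of 20 | CC[C@H](C)/C=C(C)/C=C/C1=CC2=C(Cl)C(=O)[C@H](O[Si](C)(C)C(C)(C)C)[C@@]2(C3(C)OCCO3)CO1 | intermediate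
22 | ethyl vinyl ether | C=COCC | starting material
23 | 1-ethoxyvinyllithium | [Li]C(=C)OCC | intermediate
24 | (6S,7R,7aS)-6-(1-ethoxyvinyl) carbinol from 21 | CC[C@H](C)/C=C(C)/C=C/C1=CC2=C(Cl)[C@@](O)(C(=C)OCC)[C@H](O[Si](C)(C)C(C)(C)C)[C@@]2(C3(C)OCCO3)CO1 | intermediate
25 | (6S,7R,7aS)-6-acetyl-5-chloro-7-(TBSO)-3-dienyl-7a-(2-methyl-1,3-dioxolan-2-yl)-1,6,7,7a-tetrahydrocyclopenta[c]pyran-6-ol | CC[C@H](C)/C=C(C)/C=C/C1=CC2=C(Cl)[C@@](O)(C(C)=O)[C@H](O[Si](C)(C)C(C)(C)C)[C@@]2(C3(C)OCCO3)CO1 | intermediate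
26 | di-tert-butoxyaluminium C6-alkoxide of 25 (acetyl oxygen coordinated to Al) | CC[C@H](C)/C=C(C)/C=C/C1=CC2=C(Cl)[C@@](O[Al](OC(C)(C)C)OC(C)(C)C)(C(C)=O)[C@H](O[Si](C)(C)C(C)(C)C)[C@@]2(C3(C)OCCO3)CO1 | intermediate
27 | (7R,8R,8aS)-5-chloro-8-(TBSO)-3-dienyl-7-hydroxy-7-methyl-8a-(2-methyl-1,3-dioxolan-2-yl)-1,7,8,8a-tetrahydro-6H-isochromen-6-one | CC[C@H](C)/C=C(C)/C=C/C1=CC2=C(Cl)C(=O)[C@](C)(O)[C@H](O[Si](C)(C)C(C)(C)C)[C@@]2(C3(C)OCCO3)CO1 | intermediate
28 | (7R,8R,8aS)-7,8-diol with C9 dioxolane | CC[C@H](C)/C=C(C)/C=C/C1=CC2=C(Cl)C(=O)[C@](C)(O)[C@H](O)[C@@]2(C3(C)OCCO3)CO1 | intermediate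
29 | (7R,8R,8aS)-8a-acetyl-5-chloro-3-[(1E,3E,5S)-3,5-dimethylhepta-1,3-dien-1-yl]-7,8-dihydroxy-7-methyl-1,7,8,8a-tetrahydro-6H-isochromen-6-one | CC[C@H](C)/C=C(C)/C=C/C1=CC2=C(Cl)C(=O)[C@](C)(O)[C@H](O)[C@@]2(C(C)=O)CO1 | target

**Step count**
- Total step count: 21.
- Longest linear sequence: 16 steps (8 to 29, steps 6–21). The side-chain branch has 5 steps before the union in step 13.

**The three steps most likely to fail**

**Step 19 (key step).** Several processes may go wrong:
- loss of the C6 oxygen by Lewis-acid ionisation, which the ring A dienol ether assists;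
- shift of the vinylic carbon C5 instead of C8;
- transfer of the silyl group between the cis oxygens on C8 and C6;
- reaction through an unchelated rotamer, with erosion of the C7 configuration.

The fallback runs the same 1,2-shift before ring A and the chlorine are in place. That substrate has no enol-ether donor and therefore tolerates stronger activation. It sets out from 18. Addition of 23 (made as in step 18) gives the enol ether carbinol F1, and dilute acid gives the monocyclic 1-acetylcyclopentenol F2. Al(OtBu)3 in warm toluene expands this to the 3-alkynylcyclohexenone ketol F3. Buffered HF·pyridine frees the primary alcohol F4, and AuCl(PPh3)/AgOTf closes ring A to the deschloro bicycle F5. N-Chlorosuccinimide then chlorinates C5, which brings the sequence back to the route at 27.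

**Step 14.** The tertiary alcohol is both allylic and propargylic, so acid may ionise it. The oxygen may drift to the alkyne terminus (Meyer–Schuster-type enone formation), and the excess chromium reagent may damage the dienyne. The fallback separates the transposition from the oxidation. It sets out from 17. Catalytic Ph3SiOReO3 in Et2O at low temperature moves the hydroxyl group by a metal-oxo [3,3] shift toward the conjugated secondary allylic alcohol F6. MnO2 in CH2Cl2 then oxidises this alcohol, which comes back to the route at 18.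

**Step 11.** The very electrophilic enedione may suffer uncatalysed background reduction, over-reduction to the diol or conjugate reduction. The catalyst may also discriminate poorly between the vinylic and quaternary flanks, so that selection between the enantiotopic carbonyls is poor. The fallback moves the desymmetrisation to the saturated 2,2-disubstituted cyclopentane-1,3-dione, the substrate class for which this reduction is established. It sets out from 13. H2 over Pd/C gives the saturated dione F7, and (R)-Me-CBS with catecholborane gives the hydroxy ketone F8. TBSOTf with 2,6-lutidine gives the bis-silyl ether F9. IBX dehydrogenation (or a Saegusa–Ito sequence) reinstalls C5=C6 and comes back to the route at 15.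

**Further compounds**
F1 | step 19 | (1S,4S,5R)-3-alkynyl-1-(1-ethoxyvinyl)-5-(TBSO)-4-[(TBSO)methyl]-4-(2-methyl-1,3-dioxolan-2-yl)cyclopent-2-en-1-ol | CC[C@H](C)/C=C(C)/C=C/C#CC1=C[C@@](O)(C(=C)OCC)[C@H](O[Si](C)(C)C(C)(C)C)[C@@]1(C2(C)OCCO2)CO[Si](C)(C)C(C)(C)C
F2 | step 19 | monocyclic 1-acetyl-3-alkynylcyclopent-2-en-1-ol (acetyl anti to the C8 silyl ether) | CC[C@H](C)/C=C(C)/C=C/C#CC1=C[C@@](O)(C(C)=O)[C@H](O[Si](C)(C)C(C)(C)C)[C@@]1(C2(C)OCCO2)CO[Si](C)(C)C(C)(C)C
F3 | step 19 | ring-expanded 3-alkynyl-6-hydroxy-6-methylcyclohex-2-en-1-one with C8 and C1 silyl ethers | CC[C@H](C)/C=C(C)/C=C/C#CC1=CC(=O)[C@](C)(O)[C@H](O[Si](C)(C)C(C)(C)C)[C@@]1(C2(C)OCCO2)CO[Si](C)(C)C(C)(C)C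
F4 | step 19 | primary alcohol from F3 | CC[C@H](C)/C=C(C)/C=C/C#CC1=CC(=O)[C@](C)(O)[C@H](O[Si](C)(C)C(C)(C)C)[C@@]1(C2(C)OCCO2)CO
F5 | step 19 | 5-deschloro analogue of 27 | CC[C@H](C)/C=C(C)/C=C/C1=CC2=CC(=O)[C@](C)(O)[C@H](O[Si](C)(C)C(C)(C)C)[C@@]2(C3(C)OCCO3)CO1
F6 | step 14 | transposed secondary allylic alcohol (C6–OH, C4a=C5, drawn for a suprafacial shift) | CC[C@H](C)/C=C(C)/C=C/C#CC1=C[C@H](O)[C@H](O[Si](C)(C)C(C)(C)C)[C@@]1(C2(C)OCCO2)CO[Si](C)(C)C(C)(C)C
F7 | step 11 | 2-[(TBSO)methyl]-2-(2-methyl-1,3-dioxolan-2-yl)cyclopentane-1,3-dione (achiral) | CC1(OCCO1)C2(CO[Si](C)(C)C(C)(C)C)C(=O)CCC2=O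
F8 | step 11 | (2S,3S)-3-hydroxy-2-[(TBSO)methyl]-2-(2-methyl-1,3-dioxolan-2-yl)cyclopentan-1-one | O=C1CC[C@H](O)[C@@]1(C2(C)OCCO2)CO[Si](C)(C)C(C)(C)C
F9 | step 11 | (2S,3S)-3-(TBSO)-2-[(TBSO)methyl]-2-(2-methyl-1,3-dioxolan-2-yl)cyclopentan-1-one | O=C1CC[C@H](O[Si](C)(C)C(C)(C)C)[C@@]1(C2(C)OCCO2)CO[Si](C)(C)C(C)(C)C
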